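## Structural features

Locants used for every compound, open-chain ones included: C1 is the carbinol carbon carrying the tiglate, C2 the CH2, C3 the carbinol carbon carrying the isovalerate, C4 the C(CH3)2, C5 the cyclobutane CH next to C4, C6 the cyclobutane CH next to the ketone, C7 the C=O, C8 the enone CH, C9 the enone C–CH3, C10 the cyclobutane CH next to C9, and C11 the quaternary cyclobutane carbon carrying CH3 and C1. The target 29 is a longipinane-type sesquiterpenoid diester, (1R,3R,5S,6R,10R,11R), on a tricyclo[5.4.0.0^2,8]undecane: the cyclobutane C5–C6–C11–C10 is bridged across C6/C10 by the enone C7(=O)–C8=C9(CH3) (a verbenone-like bicyclo[3.1.1]heptenone) and, on the opposite face, across C5/C11 by C1–C2–C3–C4 (a bicyclo[4.1.1]octane). All four cyclobutane carbons are contiguous stereocentres (C11 quaternary, its methyl syn to the enone bridge), and C1 and C3, trans to each other on the seven-membered ring, each stand next to a quaternary carbon. Fragile points are the E-configured tiglate, two hindered secondary esters that must be told apart, and the strained ring: any intermediate with oxygen on C5 and a ketone at C7 or C3 is a β-ketol open to retro-aldol cleavage. The real difficulty is that the cyclobutane is bridged on both diagonals, so neither a parallel [2+2] nor an SN2 closure (C5 is neopentyl, C11 quaternary) fits. The key step exploits the fact that C5 carries only H and one carbon (C4) while C11 carries CH3 and a chain. This is the pattern left when a ketene carbonyl carbon (C5) and its α-carbon (C10) add across a trisubstituted alkene C6=C11, and with that cut all fifteen skeletal carbons lie on one farnesane chain C5–C10–C9–C8–C7–C6–C11–C1–C2–C3–C4. The C5 carbonyl so created is not in the target: it faces the C1 chain across the cyclobutane, serves to close the seven-membered ring at C4–C5, and is then erased. In one sentence: an open-chain, trioxygenated farnesoyl chloride is closed by an intramolecular vinylketene–alkene [2+2] cycloaddition.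

## Logic of the disconnections

29 ⇒ 27 (through 28). The C7 ketone and the C8=C9 bond are taken back to a C7 silyl-free carbinol and a C9 exocyclic methylene. The C7 carbinol is the stereocontrol element of the key step and must stay masked while C5 carries oxygen. The forward step needs an oxidation and a base-mediated alkene shift that leave two esters untouched.

27 ⇒ 26 ⇒ 24 + 25 ⇒ 22 + 23. The two acyl–O bonds and the C3–H bond are cut. A hydride-transfer esterification of β-hydroxy ketone 22 with aldehyde 23 sets C3 anti to C1, places the tiglate on C1 and leaves only the C3 hydroxyl for 25, so the two neopentyl alcohols are never both free. The demand is intramolecular hydride delivery across the seven-membered ring from a conjugated aldehyde.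

22 ⇒ 21 ⇒ 20 ⇒ 19. The C5–H bond is traced to a C5–OH, the residue of the ring closure. A C5 radical cannot eliminate (two bridgeheads and a quaternary neighbour) and cannot invert (C4 is tied back by the ring). The demand is acylation of a hindered tertiary ketol without retro-aldol, and hydrogen transfer faster than cyclobutane opening.

19 ⇒ 17 (through 18). The C4–C5 bond is cut as an aldol between a C3/C4 enolate and the C5 cyclobutanone. This removes the seven-membered ring and the C4 quaternary centre. The enolate must form only towards C4 (hence the α-benzoyloxy ketone and SmI2) and attack the one face of C5 that the C1 chain can reach.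

17 ⇒ 14 (through 15 and 16), the key disconnection. The C5–C6 and C10–C11 bonds are cut as a ketene–alkene [2+2]. The cyclobutane, the bicyclo[3.1.1]heptane and three stereocentres (C6, C10, C11) disappear, leaving an open chain with two carbinol stereocentres. The forward step must close in the crossed sense, transfer the E geometry of C6=C11 to C11, and take the alkene face dictated by C7.

14 ⇒ 13 ⇒ 12 ⇒ 8 + 11, with 11 ⇒ 9. The C7–C8 bond is cut as a vinylogous aldol. It splits the chain into a C10 aldehyde and a C5 dienolate and sets C7. The demand is γ-selectivity, an E enoate and Si-face addition to 8.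

8 ⇒ 7 ⇒ 6 ⇒ 5 ⇒ 3 + 4, with 3 ⇒ 2 ⇒ 1. The C1–C2 bond is cut as a methyl ketone aldol onto enal 4. It sets C1 and leaves three C5 building blocks (1, 4, 9). The demand is Re-face addition and orthogonal masking of the C1 and C7 oxygens.

## Other disconnections considered

Alternative 1: The enone half is verbenone, so the first idea is the chiral pool. Cut C2–C3 (aldol) and, behind it, C11–C1 and C5–C4, back to (1R,5R)-verbenone A1. The forward key step would be an intramolecular aldol of keto aldehyde A2 (acetyl in place of the anti methyl on C11, a 2-methyl-1-oxopropan-2-yl group on C5). A2 needs two C–C bonds at the least reactive positions of A1, the anti methyl of the gem-dimethyl bridge and the unactivated methylene bridge, with no handle to direct either. The detours would cost far more steps than building both substituents into the alkene and ketene of 16, and C1 would still have to be set.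

Alternative 2: Keep both bridges and cut the cyclobutane transannularly: C5–C6 and C10–C11 from the eleven-membered humulene-type trienone A3. The forward key step would be a crossed transannular enone–alkene photocycloaddition of A3. The two alkenes are linked by three and by four atoms, and stepwise diradical closure of such units favours the parallel mode, which gives a fused 5-4-6 skeleton and not the doubly bridged one. Excited-state E/Z isomerisation would erase the geometry that defines C11, nothing in A3 selects the alkene faces relative to C1 and C3, and an eleven-membered ring is no easier to make than chain 14.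

Alternative 3: The classical four-ring closure: cut C5–C6 by intramolecular alkylation. The forward key step would be displacement of the C5 sulfonate of bicyclo[5.4.0]undecenone tosylate A4 by its C6 enolate. C5 is a neopentyl secondary carbon next to C4, so SN2 with inversion would be slow relative to elimination or fragmentation. The leaving group must also sit anti to C6 in a flexible seven-membered ring, and C5, C10 and C11 must all be set before the key step instead of by it, which lengthens the route.

Key step: step 11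

Remark on the chemistry: 4 (the C5 aldehyde of industrial vitamin A manufacture) is taken as purchasable; it is otherwise one step from prenyl acetate with SeO2/t-BuOOH.

Remark on the chemistry: the antipode of the bisphosphoramide in steps 3 and 8 is specified by the aldehyde face that must be attacked; the antipodes named are those expected to deliver that face.

## Route

Step 1
Reactants: 1 3-hydroxy-3-methylbutan-2-one
Product: 2 2-methyl-3-oxobutan-2-yl benzoate
Conditions: BzCl, Et3N, DMAP (cat.), CH2Cl2, 0 °C to reflux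
Reagents that add atoms: benzoyl chloride, O=C(Cl)c1ccccc1
Why: DMAP-catalysed acylation of a tertiary α-hydroxy ketone; the benzoate is the leaving group that later gives the C3/C4 enolate regiospecifically.

Step 2
Reactants: 2 2-methyl-3-oxobutan-2-yl benzoate
Product: 3 2-methyl-3-[(trimethylsilyl)oxy]but-3-en-2-yl benzoate
Conditions: TMSOTf, Et3N, CH2Cl2, 0 °C
Reagents that add atoms: trimethylsilyl trifluoromethanesulfonate, C[Si](C)(C)OS(=O)(=O)C(F)(F)F
Why: Soft enolisation and O-silylation; only the methyl group has α-hydrogens, so one enol silane forms.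

Step 3
Reactants: 3 2-methyl-3-[(trimethylsilyl)oxy]but-3-en-2-yl benzoate; 4 (2E)-4-acetoxy-2-methylbut-2-enal
Product: 5 (5R,6E)-8-acetoxy-5-hydroxy-2,6-dimethyl-3-oxooct-6-en-2-yl benzoate (C1 is R)
Conditions: SiCl4, (R,R)-binaphthyldiamine-derived bisphosphoramide (5 mol %, antipode for Re-face attack), CH2Cl2, −78 °C; aq. NaHCO3
Reagents that add atoms: none
Why: Lewis-base-activated SiCl4 Mukaiyama aldol of a methyl ketone enol silane with an α-methyl enal (1,2-addition only); the chiral silicon cation shields one aldehyde face and Re-face attack sets C1 as R.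

Step 4
Reactants: 5 (5R,6E)-8-acetoxy-5-hydroxy-2,6-dimethyl-3-oxooct-6-en-2-yl benzoate
Product: 6 (5R,6E)-8-acetoxy-2,6-dimethyl-3-oxo-5-[(triethylsilyl)oxy]oct-6-en-2-yl benzoate
Conditions: TESCl, imidazole, DMF, 0 °C
Reagents that add atoms: chlorotriethylsilane, CC[Si](Cl)(CC)CC
Why: Standard silylation of the β-hydroxy ketone; TES is chosen so that it can later be removed beside the C7 TBS ether.

Step 5
Reactants: 6 (5R,6E)-8-acetoxy-2,6-dimethyl-3-oxo-5-[(triethylsilyl)oxy]oct-6-en-2-yl benzoate
Product: 7 (5R,6E)-8-hydroxy-2,6-dimethyl-3-oxo-5-[(triethylsilyl)oxy]oct-6-en-2-yl benzoate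
Conditions: K2CO3 (cat.), MeOH, 0 °C
Reagents that add atoms: none
Why: Transesterification of the primary allylic acetate, which is far faster than attack on the tertiary benzoate or loss of the TES ether at 0 °C.

Step 6
Reactants: 7 (5R,6E)-8-hydroxy-2,6-dimethyl-3-oxo-5-[(triethylsilyl)oxy]oct-6-en-2-yl benzoate
Product: 8 (5R,6E)-2,6-dimethyl-3,8-dioxo-5-[(triethylsilyl)oxy]oct-6-en-2-yl benzoate
Conditions: MnO2, CH2Cl2, rt
Reagents that add atoms: none
Why: Chemoselective oxidation of the allylic alcohol to the C7 enal with retention of the E geometry.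

Step 7
Reactants: 9 methyl 3-methylbut-2-enoate
Product: 11 tert-butyl[(1-methoxy-3-methylbuta-1,3-dien-1-yl)oxy]dimethylsilane, via lithium dienolate 10 (not isolated)
Conditions: LiN(iPr)2, THF, −78 °C; then TBSCl, DMPU, −78 °C to rt
Reagents that add atoms: tert-butyldimethylsilyl chloride, CC(C)(C)[Si](C)(C)Cl
Why: γ-Deprotonation gives the extended dienolate, which is silylated on oxygen to the silyl ketene acetal used for vinylogous aldol reactions.

Step 8
Reactants: 8 (5R,6E)-2,6-dimethyl-3,8-dioxo-5-[(triethylsilyl)oxy]oct-6-en-2-yl benzoate; 11 tert-butyl[(1-methoxy-3-methylbuta-1,3-dien-1-yl)oxy]dimethylsilane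
Product: 12 methyl (2E,5S,6E,8R)-11-(benzoyloxy)-5-hydroxy-3,7,11-trimethyl-10-oxo-8-[(triethylsilyl)oxy]dodeca-2,6-dienoate (C7 is S, C1 is R)
Conditions: SiCl4, (S,S)-binaphthyldiamine-derived bisphosphoramide (5 mol %, antipode for Si-face attack), iPr2NEt (cat.), CH2Cl2, −78 °C; aq. NaHCO3
Reagents that add atoms: none
Why: Catalytic enantioselective vinylogous Mukaiyama aldol; the hindered ketene acetal reacts at its γ-carbon to give the E enoate, and catalyst-controlled Si-face attack sets C7 as S. The hindered C3 ketone does not compete with the enal.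

Step 9
Reactants: 12 methyl (2E,5S,6E,8R)-11-(benzoyloxy)-5-hydroxy-3,7,11-trimethyl-10-oxo-8-[(triethylsilyl)oxy]dodeca-2,6-dienoate
Product: 13 methyl (2E,5S,6E,8R)-11-(benzoyloxy)-5-[(tert-butyldimethylsilyl)oxy]-3,7,11-trimethyl-10-oxo-8-[(triethylsilyl)oxy]dodeca-2,6-dienoate
Conditions: TBSCl, imidazole, DMF, rt
Reagents that add atoms: tert-butyldimethylsilyl chloride, CC(C)(C)[Si](C)(C)Cl
Why: Standard silylation; the TBS ether on C7 outlasts the TES ether on C1 and becomes the steric control element of step 11.

Step 10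
Reactants: 13 methyl (2E,5S,6E,8R)-11-(benzoyloxy)-5-[(tert-butyldimethylsilyl)oxy]-3,7,11-trimethyl-10-oxo-8-[(triethylsilyl)oxy]dodeca-2,6-dienoate
Product: 14 (2E,5S,6E,8R)-11-(benzoyloxy)-5-[(tert-butyldimethylsilyl)oxy]-3,7,11-trimethyl-10-oxo-8-[(triethylsilyl)oxy]dodeca-2,6-dienoic acid
Conditions: Me3SnOH, 1,2-dichloroethane, 80 °C; cold dil. HCl wash
Reagents that add atoms: trimethyltin hydroxide, C[Sn](C)(C)O
Why: Near-neutral methyl ester cleavage that spares the tertiary benzoate, both silyl ethers and the β-silyloxy ketone.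

Step 11
Reactants: 14 (2E,5S,6E,8R)-11-(benzoyloxy)-5-[(tert-butyldimethylsilyl)oxy]-3,7,11-trimethyl-10-oxo-8-[(triethylsilyl)oxy]dodeca-2,6-dienoic acid
Product: 17 bicyclic cyclobutanone (bicyclo[3.1.1]heptan-6-one: C5=O and C11 as one-carbon bridges, C6 and C10 bridgeheads, C7–OTBS, C9=CH2, C11 carrying CH3 syn to the C7–C9 bridge and the chain C1H(OTES)–C2H2–C3(=O)–C4(CH3)2–OBz anti; 1R,6R,7S,10R,11R), via acid chloride 15 (not isolated), via vinylketene 16 (not isolated)
Conditions: 1-chloro-N,N,2-trimethylprop-1-en-1-amine, CH2Cl2, 0 °C; then slow addition to Et3N, toluene (high dilution), 110 °C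
Reagents that add atoms: none
Why: Dehydrochlorination of the (E)-3-methylalk-2-enoyl chloride 15 at the γ-methyl group, which lies syn to the carbonyl, gives vinylketene 16, and this adds across C6=C11 in a thermal, concerted but asynchronous [2+2] cycloaddition; the closest known reaction type is the intramolecular cycloaddition of vinylketenes from geranoyl- and farnesoyl-type chlorides, which gives 2-methylenebicyclo[3.1.1]heptan-6-ones. The electrophilic ketene carbon C5 bonds to C6 and the ketene α-carbon C10 bonds to C11, the alkene end that best carries positive charge, so the closure is crossed: the six-membered ring C6–C7–C8–C9–C10–C11 closes at C11 and the four-membered ring C5–C6–C11–C10 forms as the pair of one-carbon bridges of a bicyclo[3.1.1]heptane, not as a fused bicyclo[3.2.0]heptane. Addition is suprafacial on the E alkene, so the C11 methyl (cis to C7 on the alkene) ends syn to the C7–C9 bridge and the C1 chain ends anti, pointing at the anti face of the new C5 carbonyl; C10 is fixed by the bicyclic constraint. The absolute configuration is relayed from C7: the tether atom C8 must rise from one alkene face, and of the two remaining C7 substituents the one that flanks the cis C11 methyl must be H and not OTBS (allylic 1,3-strain, and the C–O bond then lies near the alkene plane where it withdraws least), so 7S leads to 6R,10R,11R. The selectivities needed are the crossed regiochemistry (secured by the polarity of the trisubstituted alkene), reaction at C6=C11 and not at C9=CH2 or the carbonyls (secured by the three-atom tether) and one alkene face (secured by C7). High dilution and slow addition hold back ketene dimerisation.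

Step 12
Reactants: 17 bicyclic cyclobutanone (1R,6R,7S,10R,11R)
Product: 19 tricyclic ketol (C4–C5 bond closed; C5–OH, C3=O, C1–OTES, C7–OTBS, C9=CH2; 1R,5R,6R,7S,10R,11R), via samarium enolate 18 (not isolated)
Conditions: SmI2 (2.2 equiv), THF, −78 to −40 °C; sat. aq. NH4Cl
Reagents that add atoms: none
Why: Two-electron reductive cleavage of the α-benzoyloxy ketone gives a trivalent samarium enolate only at C3/C4, which adds in a Reformatsky-type aldol to the strained, highly electrophilic cyclobutanone. The C1 chain can reach only the anti face of C5, so the new C4–C5 bond is anti and the hydroxyl syn; C4 is not stereogenic.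

Step 13
Reactants: 19 tricyclic ketol (1R,5R,6R,7S,10R,11R)
Product: 20 tricyclic methyl oxalate (C5–O–CO–CO2CH3; otherwise as 19; 1R,5R,6R,7S,10R,11R)
Conditions: ClCOCO2Me, pyridine, DMAP (cat.), CH2Cl2, 0 °C
Reagents that add atoms: methyl chlorooxoacetate, COC(=O)C(=O)Cl
Why: Acylation of the only free (tertiary) hydroxyl with a small, very reactive acyl chloride under weakly basic conditions gives the radical precursor; dehydration is impossible (two bridgeheads, one quaternary carbon).

Step 14
Reactants: 20 tricyclic methyl oxalate (1R,5R,6R,7S,10R,11R)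
Product: 21 tricyclic ketone (C5–H, C3=O, C1–OTES, C7–OTBS, C9=CH2; 1R,5S,6R,7S,10R,11R)
Conditions: Bu3SnH (excess), AIBN (cat.), toluene, 110 °C
Reagents that add atoms: none
Why: Barton–McCombie-type radical deoxygenation of a tertiary methyl oxalate. The C5 radical has its orbital perpendicular to the cyclobutane bonds (slow ring opening), and hydrogen can enter only on the side the oxygen left, because C4 is held anti by the ring; this gives 5S.

Step 15
Reactants: 21 tricyclic ketone (1R,5S,6R,7S,10R,11R)
Product: 22 tricyclic β-hydroxy ketone (C1–OH, C3=O, C7–OTBS, C9=CH2; 1R,5S,6R,7S,10R,11R)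
Conditions: PPTS, MeOH/CH2Cl2, 0 °C
Reagents that add atoms: none
Why: Acid-catalysed solvolysis removes the secondary TES ether much faster than the more hindered TBS ether; no base is present, so retro-aldol is avoided.

Step 16
Reactants: 22 tricyclic β-hydroxy ketone (1R,5S,6R,7S,10R,11R); 23 (2E)-2-methylbut-2-enal
Product: 24 hydroxy tiglate (C1–O-tigloyl, C3–OH, C7–OTBS, C9=CH2; 1R,3R,5S,6R,7S,10R,11R)
Conditions: 23 (5 equiv), SmI2 (0.3 equiv), THF, −10 °C
Reagents that add atoms: none
Why: Evans–Tishchenko reaction: the hemiacetal of the C1 hydroxyl with 23, held on trivalent samarium, transfers its hydride to the C3 carbonyl on the face syn to the C1 oxygen. This gives the 1,3-anti (3R) alcohol and leaves the tiglate on C1, so one step sets C3, installs the tiglate and tells the two oxygens apart.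

Step 17
Reactants: 24 hydroxy tiglate (1R,3R,5S,6R,7S,10R,11R); 25 3-methylbutanoyl chloride
Product: 26 diester silyl ether (C1–O-tigloyl, C3–O-isovaleryl, C7–OTBS, C9=CH2; 1R,3R,5S,6R,7S,10R,11R)
Conditions: pyridine, DMAP, CH2Cl2, 0 °C to rt
Reagents that add atoms: none
Why: DMAP-catalysed acylation of the only free hydroxyl; no stereocentre is touched.

Step 18
Reactants: 26 diester silyl ether (1R,3R,5S,6R,7S,10R,11R)
Product: 27 diester alcohol (C7–OH, C9=CH2; 1R,3R,5S,6R,7S,10R,11R)
Conditions: HF·pyridine, pyridine, THF, 0 °C to rt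
Reagents that add atoms: none
Why: Buffered fluoride desilylation that spares both esters; C5 no longer carries oxygen, so the C7 oxygen can now be released.

Step 19
Reactants: 27 diester alcohol (1R,3R,5S,6R,7S,10R,11R)
Product: 29 target CNP0194415.1 (C1–O-tigloyl, C3–O-isovaleryl, C7=O, C8=C9; 1R,3R,5S,6R,10R,11R), via deconjugated ketone 28 (not isolated)
Conditions: DMP (1,1,1-triacetoxy-1,2-benziodoxol-3-one), NaHCO3, CH2Cl2, rt; then DBU (cat.), rt
Reagents that add atoms: none
Why: Periodinane oxidation of the C7 carbinol, then base-mediated shift of the exocyclic alkene into conjugation through the C7/C8 dienolate (C6 is a bridgehead and cannot enolise), gives the verbenone-type enone. The tiglate is the thermodynamically preferred ester geometry and no β-leaving group is present.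

## Compound list

1 | 3-hydroxy-3-methylbutan-2-one | CC(=O)C(C)(C)O | starting material
2 | 2-methyl-3-oxobutan-2-yl benzoate | CC(=O)C(C)(C)OC(=O)c1ccccc1 | intermediate
3 | 2-methyl-3-[(trimethylsilyl)oxy]but-3-en-2-yl benzoate | C=C(O[Si](C)(C)C)C(C)(C)OC(=O)c1ccccc1 | intermediate
4 | (2E)-4-acetoxy-2-methylbut-2-enal | CC(=O)OC/C=C(\C)C=O | starting material
5 | (5R,6E)-8-acetoxy-5-hydroxy-2,6-dimethyl-3-oxooct-6-en-2-yl benzoate | CC(=O)OC/C=C(\C)[C@H](O)CC(=O)C(C)(C)OC(=O)c1ccccc1 | intermediate
6 | (5R,6E)-8-acetoxy-2,6-dimethyl-3-oxo-5-[(triethylsilyl)oxy]oct-6-en-2-yl benzoate | CC(=O)OC/C=C(\C)[C@H](O[Si](CC)(CC)CC)CC(=O)C(C)(C)OC(=O)c1ccccc1 | intermediate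
7 | (5R,6E)-8-hydroxy-2,6-dimethyl-3-oxo-5-[(triethylsilyl)oxy]oct-6-en-2-yl benzoate | OC/C=C(\C)[C@H](O[Si](CC)(CC)CC)CC(=O)C(C)(C)OC(=O)c1ccccc1 | intermediate
8 | (5R,6E)-2,6-dimethyl-3,8-dioxo-5-[(triethylsilyl)oxy]oct-6-en-2-yl benzoate | O=C/C=C(\C)[C@H](O[Si](CC)(CC)CC)CC(=O)C(C)(C)OC(=O)c1ccccc1 | intermediate
9 | methyl 3-methylbut-2-enoate | COC(=O)C=C(C)C | starting material
10 | lithium 1-methoxy-3-methylbuta-1,3-dien-1-olate (not isolated) | [Li+].[O-]C(OC)=CC(C)=C | intermediate
11 | tert-butyl[(1-methoxy-3-methylbuta-1,3-dien-1-yl)oxy]dimethylsilane (ketene acetal geometry immaterial) | C=C(C)C=C(OC)O[Si](C)(C)C(C)(C)C | intermediate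
12 | methyl (2E,5S,6E,8R)-11-(benzoyloxy)-5-hydroxy-3,7,11-trimethyl-10-oxo-8-[(triethylsilyl)oxy]dodeca-2,6-dienoate | COC(=O)/C=C(\C)C[C@H](O)/C=C(\C)[C@H](O[Si](CC)(CC)CC)CC(=O)C(C)(C)OC(=O)c1ccccc1 | intermediate
13 | methyl (2E,5S,6E,8R)-11-(benzoyloxy)-5-[(tert-butyldimethylsilyl)oxy]-3,7,11-trimethyl-10-oxo-8-[(triethylsilyl)oxy]dodeca-2,6-dienoate | COC(=O)/C=C(\C)C[C@H](O[Si](C)(C)C(C)(C)C)/C=C(\C)[C@H](O[Si](CC)(CC)CC)CC(=O)C(C)(C)OC(=O)c1ccccc1 | intermediate
14 | (2E,5S,6E,8R)-11-(benzoyloxy)-5-[(tert-butyldimethylsilyl)oxy]-3,7,11-trimethyl-10-oxo-8-[(triethylsilyl)oxy]dodeca-2,6-dienoic acid | OC(=O)/C=C(\C)C[C@H](O[Si](C)(C)C(C)(C)C)/C=C(\C)[C@H](O[Si](CC)(CC)CC)CC(=O)C(C)(C)OC(=O)c1ccccc1 | intermediate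
15 | acid chloride of 14 (2E,5S,6E,8R; not isolated) | ClC(=O)/C=C(\C)C[C@H](O[Si](C)(C)C(C)(C)C)/C=C(\C)[C@H](O[Si](CC)(CC)CC)CC(=O)C(C)(C)OC(=O)c1ccccc1 | intermediate
16 | vinylketene (O=C=CH–C(=CH2)–CH2– head on the chain of 15; 5S,6E,8R in chain numbering; not isolated) | O=C=CC(=C)C[C@H](O[Si](C)(C)C(C)(C)C)/C=C(\C)[C@H](O[Si](CC)(CC)CC)CC(=O)C(C)(C)OC(=O)c1ccccc1 | intermediate
17 | bicyclic cyclobutanone (C5=O, C7–OTBS, C9=CH2, C11 with CH3 syn and the C1(OTES)–C2–C3(=O)–C4(CH3)2OBz chain anti; 1R,6R,7S,10R,11R) | O=C1[C@H]2[C@@H](O[Si](C)(C)C(C)(C)C)CC(=C)[C@@H]1[C@@]2(C)[C@H](O[Si](CC)(CC)CC)CC(=O)C(C)(C)OC(=O)c1ccccc1 | intermediate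
18 | trivalent samarium enolate of 17 (C3(OSmI2)=C4(CH3)2; not isolated) | O=C1[C@H]2[C@@H](O[Si](C)(C)C(C)(C)C)CC(=C)[C@@H]1[C@@]2(C)[C@H](O[Si](CC)(CC)CC)CC(O[Sm](I)I)=C(C)C | intermediate
19 | tricyclic ketol (C5–OH, C3=O, C1–OTES, C7–OTBS, C9=CH2; 1R,5R,6R,7S,10R,11R) | CC[Si](CC)(CC)O[C@@H]1CC(=O)C(C)(C)[C@]2(O)[C@H]3[C@@H](O[Si](C)(C)C(C)(C)C)CC(=C)[C@@H]2[C@]31C | intermediate
20 | tricyclic methyl oxalate (C5–O–CO–CO2CH3; 1R,5R,6R,7S,10R,11R) | CC[Si](CC)(CC)O[C@@H]1CC(=O)C(C)(C)[C@]2(OC(=O)C(=O)OC)[C@H]3[C@@H](O[Si](C)(C)C(C)(C)C)CC(=C)[C@@H]2[C@]31C | intermediate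
21 | tricyclic ketone (C5–H, C3=O, C1–OTES, C7–OTBS, C9=CH2; 1R,5S,6R,7S,10R,11R) | CC[Si](CC)(CC)O[C@@H]1CC(=O)C(C)(C)[C@@H]2[C@H]3[C@@H](O[Si](C)(C)C(C)(C)C)CC(=C)[C@@H]2[C@]31C | intermediate
22 | tricyclic β-hydroxy ketone (C1–OH, C3=O, C7–OTBS, C9=CH2; 1R,5S,6R,7S,10R,11R) | O[C@@H]1CC(=O)C(C)(C)[C@@H]2[C@H]3[C@@H](O[Si](C)(C)C(C)(C)C)CC(=C)[C@@H]2[C@]31C | intermediate
23 | (2E)-2-methylbut-2-enal | C/C=C(\C)C=O | starting material
24 | hydroxy tiglate (C1–O-tigloyl, C3–OH, C7–OTBS, C9=CH2; 1R,3R,5S,6R,7S,10R,11R) | C/C=C(\C)C(=O)O[C@@H]1C[C@@H](O)C(C)(C)[C@@H]2[C@H]3[C@@H](O[Si](C)(C)C(C)(C)C)CC(=C)[C@@H]2[C@]31C | intermediate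
25 | 3-methylbutanoyl chloride | CC(C)CC(=O)Cl | starting material
26 | diester silyl ether (C1–O-tigloyl, C3–O-isovaleryl, C7–OTBS, C9=CH2; 1R,3R,5S,6R,7S,10R,11R) | C/C=C(\C)C(=O)O[C@@H]1C[C@@H](OC(=O)CC(C)C)C(C)(C)[C@@H]2[C@H]3[C@@H](O[Si](C)(C)C(C)(C)C)CC(=C)[C@@H]2[C@]31C | intermediate
27 | diester alcohol (C7–OH, C9=CH2; 1R,3R,5S,6R,7S,10R,11R) | C/C=C(\C)C(=O)O[C@@H]1C[C@@H](OC(=O)CC(C)C)C(C)(C)[C@@H]2[C@H]3[C@@H](O)CC(=C)[C@@H]2[C@]31C | intermediate
28 | deconjugated ketone (C7=O, C9=CH2; 1R,3R,5S,6R,10R,11R; not isolated) | C/C=C(\C)C(=O)O[C@@H]1C[C@@H](OC(=O)CC(C)C)C(C)(C)[C@@H]2[C@H]3C(=O)CC(=C)[C@@H]2[C@]31C | intermediate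
29 | CNP0194415.1 (1R,3R,5S,6R,10R,11R) | C/C=C(\C)C(=O)O[C@@H]1C[C@@H](OC(=O)CC(C)C)C(C)(C)[C@@H]2[C@H]3C(=O)C=C(C)[C@@H]2[C@]31C | target

## Step count and least certain steps

Total step count: 19. Longest linear sequence: 18 (steps 1–6 and 8–19; step 7 makes the side reagent 11).

Step 11 (key step). The most likely failure is consumption of the vinylketene by oligomerisation, or base-induced loss of the C1 silyloxy group β to the C3 ketone at 110 °C, before the cycloaddition occurs. The cause is that the C6=C11 alkene is flanked by two allylic silyloxy groups and is less nucleophilic than the hydrocarbon alkenes for which this reaction type is established. The fallback removes one of the two oxygens and moves the C7 oxidation to the end; it sets out from 7 and comes back at 29. Appel bromination of 7 (CBr4, PPh3) gives allylic bromide F1. ZnBr2-catalysed γ-alkylation of silyl dienolate 11 with F1 gives the 7-deoxy dienoate F2, and Me3SnOH gives acid F3. The same acid chloride/Et3N sequence gives bicyclic ketone F4; facial control then rests on C1 alone, so a diastereomer separation may be needed. The conditions of steps 12 to 17 then lead through ketol F5, oxalate F6, ketone F7, hydroxy ketone F8 and hydroxy tiglate F9 to diester F10. RhCl3·3H2O in ethanol moves the exocyclic alkene into the ring to give the endocyclic alkene F11. Allylic oxidation with CrO3 and 3,5-dimethylpyrazole, the pinene-to-verbenone type of oxidation, then installs the C7 ketone and gives 29.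

Step 12. The most likely failure is protonation of the samarium enolate, or reversal of the aldol, in place of ring closure. The cause is that the new bond joins a fully substituted enolate carbon to a carbonyl flanked by two bridgeheads. The fallback changes the closure to a Lewis-acid Mukaiyama aldol; it sets out from 17 and comes back at 19. SmI2 followed by TMSCl traps the enolate as the isolable trimethylsilyl enol ether F12. TiCl4 in CH2Cl2 at −78 °C then activates the cyclobutanone for an irreversible intramolecular addition of the enol silane, and aqueous work-up gives 19.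

Step 13. The most likely failure is retro-aldol opening of the seven-membered ring, or very slow acylation. The cause is that the free tertiary ketol is exposed to base while its hydroxyl is shielded by C4 and two bridgeheads. The fallback never liberates the ketol; it sets out from 17 and comes back at 20 without any new compound. Step 12 is run as written and methyl chlorooxoacetate is added to the cold samarium aldolate before work-up, so that the metal alkoxide is acylated as it is formed.

Step 16. The most likely failures are unproductive consumption of the conjugated, α-branched aldehyde (pinacol coupling, Tishchenko dimerisation), slow hemiacetal formation, and retro-aldol scrambling of C1 on the samarium alkoxide. The fallback uses an aldehyde of proven reactivity and exchanges the ester afterwards; it sets out from 22 and comes back at 26. Evans–Tishchenko reaction of 22 with 4-nitrobenzaldehyde gives hydroxy 4-nitrobenzoate F13 with the same 1,3-anti outcome. Acylation with 25 gives mixed diester F14. K2CO3 in methanol at 0 °C cleaves the activated aryl ester much faster than the hindered isovalerate and gives hydroxy isovalerate F15. Tigloyl chloride with DMAP then gives 26.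

## Further compounds

F1 | step 11 | (5R,6E)-8-bromo-2,6-dimethyl-3-oxo-5-[(triethylsilyl)oxy]oct-6-en-2-yl benzoate | BrC/C=C(\C)[C@H](O[Si](CC)(CC)CC)CC(=O)C(C)(C)OC(=O)c1ccccc1
F2 | step 11 | methyl (2E,6E,8R)-11-(benzoyloxy)-3,7,11-trimethyl-10-oxo-8-[(triethylsilyl)oxy]dodeca-2,6-dienoate | COC(=O)/C=C(\C)CC/C=C(\C)[C@H](O[Si](CC)(CC)CC)CC(=O)C(C)(C)OC(=O)c1ccccc1
F3 | step 11 | (2E,6E,8R)-11-(benzoyloxy)-3,7,11-trimethyl-10-oxo-8-[(triethylsilyl)oxy]dodeca-2,6-dienoic acid | OC(=O)/C=C(\C)CC/C=C(\C)[C@H](O[Si](CC)(CC)CC)CC(=O)C(C)(C)OC(=O)c1ccccc1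
F4 | step 11 | 7-deoxy analogue of 17 (C7H2) | O=C1[C@H]2CCC(=C)[C@@H]1[C@@]2(C)[C@H](O[Si](CC)(CC)CC)CC(=O)C(C)(C)OC(=O)c1ccccc1
F5 | step 11 | 7-deoxy analogue of 19 | CC[Si](CC)(CC)O[C@@H]1CC(=O)C(C)(C)[C@]2(O)[C@H]3CCC(=C)[C@@H]2[C@]31C
F6 | step 11 | 7-deoxy analogue of 20 | CC[Si](CC)(CC)O[C@@H]1CC(=O)C(C)(C)[C@]2(OC(=O)C(=O)OC)[C@H]3CCC(=C)[C@@H]2[C@]31C
F7 | step 11 | 7-deoxy analogue of 21 | CC[Si](CC)(CC)O[C@@H]1CC(=O)C(C)(C)[C@@H]2[C@H]3CCC(=C)[C@@H]2[C@]31C
F8 | step 11 | 7-deoxy analogue of 22 | O[C@@H]1CC(=O)C(C)(C)[C@@H]2[C@H]3CCC(=C)[C@@H]2[C@]31C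
F9 | step 11 | 7-deoxy analogue of 24 | C/C=C(\C)C(=O)O[C@@H]1C[C@@H](O)C(C)(C)[C@@H]2[C@H]3CCC(=C)[C@@H]2[C@]31C
F10 | step 11 | 7-deoxy diester with C9 exocyclic methylene | C/C=C(\C)C(=O)O[C@@H]1C[C@@H](OC(=O)CC(C)C)C(C)(C)[C@@H]2[C@H]3CCC(=C)[C@@H]2[C@]31C
F11 | step 11 | 7-deoxy diester with C8=C9 endocyclic alkene | C/C=C(\C)C(=O)O[C@@H]1C[C@@H](OC(=O)CC(C)C)C(C)(C)[C@@H]2[C@H]3CC=C(C)[C@@H]2[C@]31C
F12 | step 12 | trimethylsilyl enol ether of 17 (C3(OSiMe3)=C4(CH3)2) | O=C1[C@H]2[C@@H](O[Si](C)(C)C(C)(C)C)CC(=C)[C@@H]1[C@@]2(C)[C@H](O[Si](CC)(CC)CC)CC(O[Si](C)(C)C)=C(C)C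
F0 | step 13 | none | none
F13 | step 16 | hydroxy 4-nitrobenzoate (C1–O-(4-nitrobenzoyl), C3–OH, C7–OTBS) | O=C(O[C@@H]1C[C@@H](O)C(C)(C)[C@@H]2[C@H]3[C@@H](O[Si](C)(C)C(C)(C)C)CC(=C)[C@@H]2[C@]31C)c1ccc(cc1)[N+](=O)[O-]
F14 | step 16 | mixed diester (C1–O-(4-nitrobenzoyl), C3–O-isovaleryl, C7–OTBS) | O=C(O[C@@H]1C[C@@H](OC(=O)CC(C)C)C(C)(C)[C@@H]2[C@H]3[C@@H](O[Si](C)(C)C(C)(C)C)CC(=C)[C@@H]2[C@]31C)c1ccc(cc1)[N+](=O)[O-]
F15 | step 16 | hydroxy isovalerate (C1–OH, C3–O-isovaleryl, C7–OTBS) | O[C@@H]1C[C@@H](OC(=O)CC(C)C)C(C)(C)[C@@H]2[C@H]3[C@@H](O[Si](C)(C)C(C)(C)C)CC(=C)[C@@H]2[C@]31C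
A1 | alternative 1 | (1R,5R)-verbenone | CC1=CC(=O)[C@@H]2C[C@H]1C2(C)C
A2 | alternative 1 | keto aldehyde (verbenone core with acetyl in place of the anti methyl on C11 and 2-methyl-1-oxopropan-2-yl on C5) | CC(=O)[C@@]1(C)[C@@H]2C(=O)C=C(C)[C@H]1[C@@H]2C(C)(C)C=O
A3 | alternative 2 | eleven-membered humulene-type trienone diester (C5=C10, C8=C9, C6=C11 all E; 1R,3R) | C/C=C(\C)C(=O)O[C@@H]1C[C@@H](OC(=O)CC(C)C)C(C)(C)/C=C/C(C)=C/C(=O)/C=C1\C
A4 | alternative 3 | bicyclo[5.4.0]undecenone tosylate (C5–OTs anti to C6; C1 and C3 as TBS ethers) | CC1=CC(=O)C[C@]2(C)[C@H](O[Si](C)(C)C(C)(C)C)C[C@@H](O[Si](C)(C)C(C)(C)C)C(C)(C)[C@@H](OS(=O)(=O)c3ccc(C)cc3)[C@H]12
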